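A small charge of free catalyst, 15 mM, works on 1.5 M of starting material while its partner decays on its own.

    catalyst intermediate B → free catalyst + product (k1 = 97 h⁻¹)
    partner → decomposed reagent (k2 = 1.4 h⁻¹)
    starting material + free catalyst → catalyst intermediate A (k3 = 120 M⁻¹ h⁻¹)
    partner + catalyst intermediate A ⇌ catalyst intermediate B (K4 = 0.23 M⁻¹, k4 = 13 M⁻¹ h⁻¹)

starting material 1.5 M; partner 2.25 M; free catalyst 15 mM

1. the form that holds most of the catalyst when 10 % of the starting material are converted (catalyst intermediate B / catalyst intermediate A / free catalyst)
2. its share of the catalyst then

I followed one catalyst round the cycle. At catalyst intermediate B it goes on to product at 97 h⁻¹ or falls back at 56.5 h⁻¹, so I carried the forward chance, the forward rate over the sum of both, 0.632. Per product made, the catalyst's wait on catalyst intermediate A is the inverse of that chance times 13 M⁻¹ h⁻¹ times [partner]. Its wait on catalyst intermediate B is the inverse of 97 h⁻¹, and its wait as free catalyst is the inverse of 120 M⁻¹ h⁻¹ times [starting material]. Shares of the catalyst stand as these waits, so at 10 % conversion the other two forms together stand to catalyst intermediate A as 0.135 M⁻¹ times [partner].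

I set the partner's decay, 1.4 h⁻¹, and its use against the 0.135 M of product needed, and integrated to [partner] near 0.321 M. There the wait on catalyst intermediate A is longer than either other wait, so I took it as the resting state, at 95.8 %.

The forecast named catalyst intermediate A at 96 %, within 93 % to 98 %, on the ground that the partner decays “while turnover slows”.

The flask gave catalyst intermediate A at 95.9 %. That conversion came at 1.32 h, with product forming at 0.0368 M h⁻¹. Earlier in this flask, at 0.300 h, [partner] stood at 1.44 M and [starting material] at 1.43 M. The forward chance of 0.632 then gives catalyst intermediate A 84.0 % of the catalyst, and the flask held 83.9 %.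

Its constants were set for the occasion; what happens was integrated by code.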